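**Retrosynthetic overview**

Rings: A = hydroxylated cyclopentenone (diosphenol), B = cyclooctene, C = cyclohexane, D = cyclopentane carrying isopropyl and the acyloxy group.
1. Last come the side-chain ester (Yamaguchi) and the ring A oxidations: the tertiary carbinol at the A/B fusion and the diosphenol.
2. Ring B is closed by ring-closing metathesis (allyl + isopropenyl) after a convergent Negishi union of a ring C/D alkenylzinc with a ring A 2-iodoenone, at the carbon that becomes the fully substituted carbinol.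
3. Rings C and D are made together. Ring D is a formal [3+2] adduct: its unit C(quaternary, CH3)–CH2–CH(O) is a β-methyl enoate and its unit CH(ring fusion)–CH(isopropyl) is an isopropyl alkyne. The C/D fusion bond is shared by both rings, so a tether through the two other stereocentres of ring C lets one nickel-catalysed reductive cycloaddition close both.
4. Stereochemistry: one centre from iridium-catalysed allylic alkylation is relayed to the quaternary carbon (key step), then CBS reduction, then hydroxyl-directed hydrogenation (two centres). The ester-bearing ring C carbon and the A/B fusion are funnelled by epimerisation and enolate oxidation. Ring A and the side chain each start from one bought stereocentre.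
5. Order of ring formation: C + D (one step), A (bought), B.

Key step: step 6

Assumption: the bromo-enoate, the stannyl allyl alcohol, 4-methylpent-2-yn-1-ol, the silyloxycyclopentenone and (S)-1-bromo-2-methylbutane are taken as purchasable; the ligand enantiomer in step 3 is the one that gives the 3R product, its mirror image being equally available.

**Route**

Step 1
Reactants: 1 ethyl (E)-4-bromo-3-methylbut-2-enoate; 2 (E)-3-(tributylstannyl)prop-2-en-1-ol
Product: 3 ethyl (2E,5E)-7-hydroxy-3-methylhepta-2,5-dienoate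
Conditions: Pd2(dba)3 (2.5 mol %), AsPh3 (10 mol %), THF, 50 °C
Reagents that add atoms: none
Why: Stille coupling of an allylic bromide with an alkenylstannane should join the two carbons with retention of both alkene geometries and tolerate the free alcohol.

Step 2
Reactants: 3 ethyl (2E,5E)-7-hydroxy-3-methylhepta-2,5-dienoate
Product: 4 ethyl (2E,5E)-7-[(methoxycarbonyl)oxy]-3-methylhepta-2,5-dienoate
Conditions: ClCO2Me, pyridine, CH2Cl2, 0 °C
Reagents that add atoms: methyl chloroformate, COC(=O)Cl
Why: Acylation of the primary allylic alcohol gives the methyl carbonate, the leaving group that also supplies the base in the next step.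

Step 3
Reactants: 4 ethyl (2E,5E)-7-[(methoxycarbonyl)oxy]-3-methylhepta-2,5-dienoate; 5 dimethyl malonate
Product: 6 dimethyl 2-[(3R,5E)-7-ethoxy-5-methyl-7-oxohepta-1,5-dien-3-yl]propanedioate
Conditions: [Ir(cod)Cl]2 (2 mol %), (Sa,S,S)-O,O'-(1,1'-binaphthalene-2,2'-diyl) N,N-bis(1-phenylethyl)phosphoramidite (4 mol %), 1,5,7-triazabicyclo[4.4.0]dec-5-ene (8 mol %), THF, rt
Reagents that add atoms: none
Why: Iridium-catalysed asymmetric allylic alkylation of a linear (E)-allyl carbonate with malonate should give the branched product, the chiral phosphoramidite–iridium allyl complex setting the vinyl-bearing stereocentre (the only catalyst-made centre of the ring C/D part).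

Step 4
Reactants: 7 4-methylpent-2-yn-1-ol
Product: 8 1-bromo-4-methylpent-2-yne
Conditions: CBr4, PPh3, CH2Cl2, 0 °C
Reagents that add atoms: carbon tetrabromide, BrC(Br)(Br)Br
Why: Appel bromination of a primary propargylic alcohol is reliable and leaves the alkyne untouched.

Step 5
Reactants: 6 dimethyl 2-[(3R,5E)-7-ethoxy-5-methyl-7-oxohepta-1,5-dien-3-yl]propanedioate; 8 1-bromo-4-methylpent-2-yne
Product: 9 dimethyl 2-[(3R,5E)-7-ethoxy-5-methyl-7-oxohepta-1,5-dien-3-yl]-2-(4-methylpent-2-yn-1-yl)propanedioate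
Conditions: NaH, THF/DMF, 0 °C to rt
Reagents that add atoms: none
Why: SN2 alkylation of the malonate anion with a propargylic bromide gives the gem-diester carbon (no stereocentre), which places alkyne and enoate four atoms apart.

Step 6
Reactants: 9 dimethyl 2-[(3R,5E)-7-ethoxy-5-methyl-7-oxohepta-1,5-dien-3-yl]-2-(4-methylpent-2-yn-1-yl)propanedioate
Product: 11 dimethyl (3aS,5R)-5-ethenyl-3a-methyl-2-oxo-1-(propan-2-yl)-2,3,3a,4,5,7-hexahydro-6H-indene-6,6-dicarboxylate, via oxa-nickelacycle 10 (not isolated)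
Conditions: Ni(cod)2 (15 mol %), PBu3 (30 mol %), Et3B (3 equiv), MeOH/THF 1:8, 50 °C
Reagents that add atoms: none
Why: Proposed new method: zerovalent nickel should couple the alkyne with the β-carbon of the E-enoate by oxidative cyclisation to the seven-membered nickel enolate 10, methanol protonates the enolate carbon, and the alkenylnickel then acylates itself on the ethyl ester (loss of ethoxide) before Et3B returns nickel to the zerovalent state; the closest known reactions are the nickel-catalysed reductive [3+2] cycloaddition of enoates with alkynes to cyclopentenones (intermolecular) and that of tethered alkynyl enals to bicyclic cyclopentenols, so the new element is a tethered enoate with a fully substituted β-carbon. Ring C closes in the oxidative cyclisation by a 6-exo C–C bond formation (exo to both the alkyne and the enoate C=C), and ring D closes by 5-exo-trig attack of the alkenylnickel carbon on the ester carbonyl. The only new stereocentre, the quaternary ring-fusion carbon, should be set by the vinyl-bearing carbon of the tether, because in the chair-like transition state vinyl is equatorial and methyl axial whereas the epimer would need vinyl and methyl syn-diaxial. The step needs chemoselectivity (only the conjugated alkene is electron-poor enough for oxidative cyclisation, and syn addition holds the C–Ni bond cis to the quaternary carbon so that only the enoate carbonyl and not a malonate ester is within reach), and it needs acylation to outrun protonolysis of the alkenylnickel, which the gem-diester compression and the five-membered closure should favour.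

Step 7
Reactants: 11 dimethyl (3aS,5R)-5-ethenyl-3a-methyl-2-oxo-1-(propan-2-yl)-2,3,3a,4,5,7-hexahydro-6H-indene-6,6-dicarboxylate
Product: 12 dimethyl (2R,3aS,5R)-5-ethenyl-2-hydroxy-3a-methyl-1-(propan-2-yl)-2,3,3a,4,5,7-hexahydro-6H-indene-6,6-dicarboxylate (2-OH trans to 3a-CH3)
Conditions: (S)-2-methyl-CBS-oxazaborolidine (20 mol %), catecholborane, toluene, −78 °C; aq. NaOH
Reagents that add atoms: none
Why: Corey–Bakshi–Shibata reduction of the 2-substituted cyclopentenone should be reagent-controlled (alkenyl side large, CH2 side small) and give the 2R carbinol trans to the angular methyl, with catecholborane sparing the vinyl group.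

Step 8
Reactants: 12 dimethyl (2R,3aS,5R)-5-ethenyl-2-hydroxy-3a-methyl-1-(propan-2-yl)-2,3,3a,4,5,7-hexahydro-6H-indene-6,6-dicarboxylate
Product: 13 dimethyl (2R,3aS,5S)-5-acetyl-2-hydroxy-3a-methyl-1-(propan-2-yl)-2,3,3a,4,5,7-hexahydro-6H-indene-6,6-dicarboxylate
Conditions: PdCl2 (10 mol %), CuCl (1 equiv), O2 (1 atm), DMF/H2O 7:1, rt
Reagents that add atoms: water, O
Why: Tsuji–Wacker oxidation converts the monosubstituted vinyl group into the methyl ketone and leaves the tetrasubstituted alkene alone, which removes the only other alkene before hydrogenation and stores the future isopropenyl group.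

Step 9
Reactants: 13 dimethyl (2R,3aS,5S)-5-acetyl-2-hydroxy-3a-methyl-1-(propan-2-yl)-2,3,3a,4,5,7-hexahydro-6H-indene-6,6-dicarboxylate
Product: 14 dimethyl 5-acetyl-2-hydroxy-3a-methyl-1-(propan-2-yl)octahydro-6H-indene-6,6-dicarboxylate (trans-fused; 7a-H, 2-OH and 5-acetyl on one face, 3a-CH3 and 1-isopropyl on the other)
Conditions: [Ir(cod)(PCy3)(py)]PF6 (10 mol %), H2 (50 bar), CH2Cl2, rt
Reagents that add atoms: none
Why: Hydroxyl-directed hydrogenation with the cationic iridium catalyst should deliver both hydrogens to the face of the allylic OH, which sets the trans ring fusion and places the isopropyl group cis to the angular methyl in one event.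

Step 10
Reactants: 14 dimethyl 5-acetyl-2-hydroxy-3a-methyl-1-(propan-2-yl)octahydro-6H-indene-6,6-dicarboxylate
Product: 15 dimethyl 2-hydroxy-3a-methyl-1-(propan-2-yl)-5-(prop-1-en-2-yl)octahydro-6H-indene-6,6-dicarboxylate (stereochemistry as in 14)
Conditions: Ph3PCH3Br, KOt-Bu, THF, 0 °C to rt
Reagents that add atoms: methyltriphenylphosphonium bromide, C[P+](c1ccccc1)(c1ccccc1)c1ccccc1.[Br-]
Why: Wittig methylenation converts only the methyl ketone (the esters are inert) into the isopropenyl group, and its equatorial carbon is the thermodynamic epimer in any case.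

Step 11
Reactants: 15 dimethyl 2-hydroxy-3a-methyl-1-(propan-2-yl)-5-(prop-1-en-2-yl)octahydro-6H-indene-6,6-dicarboxylate
Product: 16 methyl 2-hydroxy-3a-methyl-1-(propan-2-yl)-5-(prop-1-en-2-yl)octahydro-1H-indene-6-carboxylate (6-CO2CH3 equatorial, trans to 5-isopropenyl, cis to 3a-CH3)
Conditions: LiCl, H2O, DMSO, 150 °C
Reagents that add atoms: none
Why: Krapcho dealkoxycarbonylation removes one ester, and the new CH centre should settle in the equatorial configuration trans to the isopropenyl group (any axial epimer is funnelled in step 13).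

Step 12
Reactants: 16 methyl 2-hydroxy-3a-methyl-1-(propan-2-yl)-5-(prop-1-en-2-yl)octahydro-1H-indene-6-carboxylate
Product: 17 2-hydroxy-N-methoxy-N,3a-dimethyl-1-(propan-2-yl)-5-(prop-1-en-2-yl)octahydro-1H-indene-6-carboxamide
Conditions: MeNH(OMe)·HCl, i-PrMgCl, THF, −20 to 0 °C
Reagents that add atoms: N,O-dimethylhydroxylamine hydrochloride, CNOC.Cl
Why: Aminolysis of the ester with the magnesium amide of N,O-dimethylhydroxylamine (Weinreb amide synthesis) works on hindered esters and tolerates the alkoxide.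

Step 13
Reactants: 17 2-hydroxy-N-methoxy-N,3a-dimethyl-1-(propan-2-yl)-5-(prop-1-en-2-yl)octahydro-1H-indene-6-carboxamide
Product: 18 1-[2-hydroxy-3a-methyl-1-(propan-2-yl)-5-(prop-1-en-2-yl)octahydro-1H-inden-6-yl]ethan-1-one (acetyl equatorial, trans to isopropenyl)
Conditions: MeMgBr, THF, 0 °C; then K2CO3, MeOH, rt
Reagents that add atoms: methylmagnesium bromide, C[Mg]Br
Why: Weinreb ketone synthesis stops at the methyl ketone, and the base treatment equilibrates the α-carbon to the diequatorial trans arrangement, so both epimers converge.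

Step 14
Reactants: 18 1-[2-hydroxy-3a-methyl-1-(propan-2-yl)-5-(prop-1-en-2-yl)octahydro-1H-inden-6-yl]ethan-1-one
Product: 19 (E)-2,4,6-triisopropylbenzenesulfonylhydrazone of 18
Conditions: 2,4,6-(i-Pr)3C6H2SO2NHNH2, HCl (cat.), THF, rt
Reagents that add atoms: 2,4,6-triisopropylbenzenesulfonohydrazide, CC(C)c1cc(C(C)C)c(S(=O)(=O)NN)c(C(C)C)c1
Why: Condensation of the methyl ketone with the arenesulfonylhydrazide gives the substrate of the Shapiro reaction.

Step 15
Reactants: 20 (R)-4-[(tert-butyldimethylsilyl)oxy]cyclopent-2-en-1-one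
Product: 22 (R)-4-methylcyclopent-2-en-1-one, via silyloxy ketone 21 (not isolated)
Conditions: Me2CuLi (from MeLi, CuI), Et2O, −78 °C; then DBU, CH2Cl2, rt
Reagents that add atoms: lithium dimethylcuprate, [Li+].C[Cu-]C
Why: Cuprate conjugate addition occurs anti to the silyloxy group and E1cB loss of silanol then moves the enone, so the bought stereocentre is exchanged for the methyl-bearing one.

Step 16
Reactants: 22 (R)-4-methylcyclopent-2-en-1-one
Product: 23 (R)-2-iodo-4-methylcyclopent-2-en-1-one
Conditions: I2, pyridine/CH2Cl2, 0 °C to rt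
Reagents that add atoms: iodine, II
Why: Pyridine-mediated α-iodination of an enone (conjugate addition of pyridine, iodination, elimination) gives the 2-iodoenone without touching the γ-stereocentre.

Step 17
Reactants: 19 (E)-2,4,6-triisopropylbenzenesulfonylhydrazone of 18; 23 (R)-2-iodo-4-methylcyclopent-2-en-1-one
Product: 26 (4R)-2-{1-[2-hydroxy-3a-methyl-1-(propan-2-yl)-5-(prop-1-en-2-yl)octahydro-1H-inden-6-yl]ethenyl}-4-methylcyclopent-2-en-1-one, via alkenyllithium 24 (not isolated), via alkenylzinc chloride 25 (not isolated)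
Conditions: n-BuLi (3.3 equiv), THF, −78 to 0 °C; ZnCl2, 0 °C; then 23, Pd(PPh3)4 (5 mol %), rt
Reagents that add atoms: none
Why: The Shapiro reaction gives the less substituted alkenyllithium, and after transmetalation to zinc a Negishi coupling with the 2-iodoenone joins the two fragments at the carbon that later becomes the fully substituted carbinol.

Step 18
Reactants: 26 (4R)-2-{1-[2-hydroxy-3a-methyl-1-(propan-2-yl)-5-(prop-1-en-2-yl)octahydro-1H-inden-6-yl]ethenyl}-4-methylcyclopent-2-en-1-one
Product: 28 3-allyl-4-methyl-2-{1-[hydrindanyl]ethenyl}cyclopentan-1-one (hydrindanyl as in 18; 2,3-trans and 3,4-trans on the cyclopentanone), via bis-silyl enol ether 27 (not isolated)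
Conditions: allylMgBr, CuBr·SMe2, Me3SiCl, THF, −78 °C; 1 M HCl, THF, 0 °C; then DBU (cat.), CH2Cl2, 0 °C, short
Reagents that add atoms: allylmagnesium bromide, C=CC[Mg]Br
Why: Silyl chloride-accelerated allylcopper conjugate addition should occur anti to the neighbouring methyl group and so set the ring A CH centre by relay, and hydrolysis with brief base equilibration should give the all-trans ketone.

Step 19
Reactants: 28 3-allyl-4-methyl-2-{1-[hydrindanyl]ethenyl}cyclopentan-1-one
Product: 29 tetracyclic ketone with rings A–D (A/B fusion trans, CH at the fusion carbon next to the exocyclic methylene, Z-trisubstituted alkene in ring B)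
Conditions: second-generation Grubbs catalyst RuCl2(H2IMes)(PCy3)(=CHPh) (10 mol %), 1,4-benzoquinone (20 mol %), toluene (2 mM), 80 °C
Reagents that add atoms: none
Why: Ring-closing metathesis of the allyl and isopropenyl groups should give the trisubstituted cyclooctene, because in the trans ketone a closure onto the hindered exocyclic methylene would need a trans-fused bicyclo[3.3.0]octene.

Step 20
Reactants: 29 tetracyclic ketone with rings A–D
Product: 31 tetracyclic ketol (A/B fusion cis, tertiary OH at the fusion carbon between the ketone and the exocyclic methylene), via hydroperoxide 30 (not isolated)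
Conditions: KOt-Bu, O2, P(OEt)3, THF/t-BuOH, −40 °C
Reagents that add atoms: dioxygen, O=O
Why: Oxygenation of the thermodynamic potassium enolate (more substituted and conjugated with the methylene) with in situ phosphite reduction should bring oxygen to the face away from the ring B CH2 on the neighbouring carbon and give the cis-fused tertiary alcohol.

Step 21
Reactants: 32 (S)-1-bromo-2-methylbutane
Product: 33 (S)-4-methylhex-1-yne
Conditions: LiC≡CH·H2NCH2CH2NH2, DMSO, 10 °C to rt
Reagents that add atoms: lithium acetylide ethylenediamine complex, [Li]C#C.NCCN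
Why: SN2 alkylation of lithium acetylide with the primary bromide leaves the bought stereocentre untouched.

Step 22
Reactants: 33 (S)-4-methylhex-1-yne
Product: 35 (2E,5S)-3,5-dimethylhept-2-en-1-ol, via alkenylalane 34 (not isolated)
Conditions: Me3Al, Cp2ZrCl2 (25 mol %), CH2Cl2, 0 °C to rt; then (CH2O)n, THF
Reagents that add atoms: trimethylaluminium, C[Al](C)C; formaldehyde (as paraformaldehyde), C=O
Why: Zirconium-catalysed carboalumination (Negishi) adds methyl and aluminium syn across the alkyne, and trapping with formaldehyde gives the E-trisubstituted allylic alcohol.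

Step 23
Reactants: 35 (2E,5S)-3,5-dimethylhept-2-en-1-ol
Product: 36 [(2R,3R)-3-methyl-3-[(2S)-2-methylbutyl]oxiran-2-yl]methanol
Conditions: Ti(Oi-Pr)4 (10 mol %), D-(−)-diethyl tartrate (12 mol %), t-BuOOH, 4 Å MS, CH2Cl2, −20 °C
Reagents that add atoms: tert-butyl hydroperoxide, CC(C)(C)OO
Why: Sharpless asymmetric epoxidation with the D-tartrate sets the tertiary C–O centre by reagent control.

Step 24
Reactants: 36 [(2R,3R)-3-methyl-3-[(2S)-2-methylbutyl]oxiran-2-yl]methanol
Product: 37 (3R,5S)-3,5-dimethylheptane-1,3-diol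
Conditions: NaAlH2(OCH2CH2OMe)2, THF, 0 °C
Reagents that add atoms: none
Why: Hydroxyl-directed hydride opening of the 2,3-epoxy alcohol at C2 gives the 1,3-diol with the tertiary centre unchanged.

Step 25
Reactants: 37 (3R,5S)-3,5-dimethylheptane-1,3-diol
Product: 38 (3R,5S)-3-hydroxy-3,5-dimethylheptanoic acid
Conditions: TEMPO (cat.), NaOCl (cat.), NaClO2, MeCN/phosphate buffer pH 6.7, 35 °C
Reagents that add atoms: sodium chlorite, [Na+].[O-]Cl=O
Why: Nitroxyl-catalysed chlorite oxidation takes the primary alcohol to the acid and cannot oxidise the tertiary alcohol.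

Step 26
Reactants: 38 (3R,5S)-3-hydroxy-3,5-dimethylheptanoic acid
Product: 40 (3R,5S)-3,5-dimethyl-3-[(triethylsilyl)oxy]heptanoic acid, via silyl ester 39 (not isolated)
Conditions: Et3SiOTf, 2,6-lutidine, CH2Cl2, 0 °C; then K2CO3, MeOH/H2O; pH 4
Reagents that add atoms: triethylsilyl trifluoromethanesulfonate, CC[Si](CC)(CC)OS(=O)(=O)C(F)(F)F
Why: Silylation of the tertiary alcohol followed by mild methanolysis of the labile silyl ester gives the protected acid.

Step 27
Reactants: 31 tetracyclic ketol; 40 (3R,5S)-3,5-dimethyl-3-[(triethylsilyl)oxy]heptanoic acid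
Product: 41 ester of 31 at the ring D hydroxyl with acid 40
Conditions: 2,4,6-Cl3C6H2COCl, Et3N, THF; then 31, DMAP, toluene, rt
Reagents that add atoms: none
Why: Yamaguchi esterification acylates the secondary ring D alcohol, while the tertiary carbinol at the ring fusion is too hindered to react.

Step 28
Reactants: 41 ester of 31 at the ring D hydroxyl with acid 40
Product: 42 acyloin (41 with a new hydroxyl on the ring A CH2 next to the ketone, both epimers)
Conditions: KN(SiMe3)2 (2.2 equiv), THF, −78 °C; then 2-(phenylsulfonyl)-3-phenyloxaziridine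
Reagents that add atoms: 2-(phenylsulfonyl)-3-phenyloxaziridine, O=S(=O)(c1ccccc1)N1OC1c1ccccc1
Why: The ketone now has a single enolisable position and is more acidic than the ester, so enolate oxidation with the N-sulfonyloxaziridine should hydroxylate that carbon, and its configuration is lost in the next step.

Step 29
Reactants: 42 acyloin
Product: 43 triethylsilyl ether of the target at the side-chain tertiary hydroxyl
Conditions: Dess–Martin periodinane, NaHCO3, CH2Cl2, 0 °C to rt
Reagents that add atoms: none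
Why: Dess–Martin oxidation of the acyloin gives the 1,2-dicarbonyl system, which exists as the enol with the tetrasubstituted C=C (diosphenol), so the methyl-bearing ring A carbon becomes planar as required.

Step 30
Reactants: 43 triethylsilyl ether of the target
Product: 44 CNP0110944.3
Conditions: HF·pyridine, pyridine, THF, 0 °C
Reagents that add atoms: none
Why: Buffered fluoride desilylation frees the tertiary alcohol of the side chain without harming the ester, the diosphenol or the allylic tertiary alcohol.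

**Compound list**

1 | ethyl (E)-4-bromo-3-methylbut-2-enoate | CCOC(=O)/C=C(\C)CBr | starting material
2 | (E)-3-(tributylstannyl)prop-2-en-1-ol | CCCC[Sn](CCCC)(CCCC)/C=C/CO | starting material
3 | ethyl (2E,5E)-7-hydroxy-3-methylhepta-2,5-dienoate | CCOC(=O)/C=C(\C)C/C=C/CO | intermediate
4 | ethyl (2E,5E)-7-[(methoxycarbonyl)oxy]-3-methylhepta-2,5-dienoate | CCOC(=O)/C=C(\C)C/C=C/COC(=O)OC | intermediate
5 | dimethyl malonate | COC(=O)CC(=O)OC | starting material
6 | dimethyl 2-[(3R,5E)-7-ethoxy-5-methyl-7-oxohepta-1,5-dien-3-yl]propanedioate | C=C[C@@H](C/C(C)=C/C(=O)OCC)C(C(=O)OC)C(=O)OC | intermediate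
7 | 4-methylpent-2-yn-1-ol | CC(C)C#CCO | starting material
8 | 1-bromo-4-methylpent-2-yne | CC(C)C#CCBr | intermediate
9 | dimethyl 2-[(3R,5E)-7-ethoxy-5-methyl-7-oxohepta-1,5-dien-3-yl]-2-(4-methylpent-2-yn-1-yl)propanedioate | C=C[C@@H](C/C(C)=C/C(=O)OCC)C(CC#CC(C)C)(C(=O)OC)C(=O)OC | intermediate
10 | seven-membered oxa-nickelacycle (nickel on the alkenyl carbon and the ester enolate oxygen, phosphines omitted) | C=C[C@H]1C[C@@]2(C)C=C(OCC)O[Ni]C(C(C)C)=C2CC1(C(=O)OC)C(=O)OC | intermediate
11 | dimethyl (3aS,5R)-5-ethenyl-3a-methyl-2-oxo-1-(propan-2-yl)-2,3,3a,4,5,7-hexahydro-6H-indene-6,6-dicarboxylate | C=C[C@H]1C[C@@]2(C)CC(=O)C(C(C)C)=C2CC1(C(=O)OC)C(=O)OC | intermediate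
12 | dimethyl (2R,3aS,5R)-5-ethenyl-2-hydroxy-3a-methyl-1-(propan-2-yl)-2,3,3a,4,5,7-hexahydro-6H-indene-6,6-dicarboxylate | C=C[C@H]1C[C@@]2(C)C[C@@H](O)C(C(C)C)=C2CC1(C(=O)OC)C(=O)OC | intermediate
13 | dimethyl (2R,3aS,5S)-5-acetyl-2-hydroxy-3a-methyl-1-(propan-2-yl)-2,3,3a,4,5,7-hexahydro-6H-indene-6,6-dicarboxylate | CC(=O)[C@H]1C[C@@]2(C)C[C@@H](O)C(C(C)C)=C2CC1(C(=O)OC)C(=O)OC | intermediate
14 | dimethyl 5-acetyl-2-hydroxy-3a-methyl-1-(propan-2-yl)octahydro-6H-indene-6,6-dicarboxylate (trans-fused) | CC(=O)[C@H]1C[C@@]2(C)C[C@@H](O)[C@H](C(C)C)[C@@H]2CC1(C(=O)OC)C(=O)OC | intermediate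
15 | dimethyl 2-hydroxy-3a-methyl-1-(propan-2-yl)-5-(prop-1-en-2-yl)octahydro-6H-indene-6,6-dicarboxylate | C=C(C)[C@H]1C[C@@]2(C)C[C@@H](O)[C@H](C(C)C)[C@@H]2CC1(C(=O)OC)C(=O)OC | intermediate
16 | methyl 2-hydroxy-3a-methyl-1-(propan-2-yl)-5-(prop-1-en-2-yl)octahydro-1H-indene-6-carboxylate | C=C(C)[C@H]1C[C@@]2(C)C[C@@H](O)[C@H](C(C)C)[C@@H]2C[C@@H]1C(=O)OC | intermediate
17 | 2-hydroxy-N-methoxy-N,3a-dimethyl-1-(propan-2-yl)-5-(prop-1-en-2-yl)octahydro-1H-indene-6-carboxamide | C=C(C)[C@H]1C[C@@]2(C)C[C@@H](O)[C@H](C(C)C)[C@@H]2C[C@@H]1C(=O)N(C)OC | intermediate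
18 | 1-[2-hydroxy-3a-methyl-1-(propan-2-yl)-5-(prop-1-en-2-yl)octahydro-1H-inden-6-yl]ethan-1-one | C=C(C)[C@H]1C[C@@]2(C)C[C@@H](O)[C@H](C(C)C)[C@@H]2C[C@@H]1C(C)=O | intermediate
19 | (E)-2,4,6-triisopropylbenzenesulfonylhydrazone of 18 | C=C(C)[C@H]1C[C@@]2(C)C[C@@H](O)[C@H](C(C)C)[C@@H]2C[C@@H]1/C(C)=N/NS(=O)(=O)c1c(C(C)C)cc(C(C)C)cc1C(C)C | intermediate
20 | (R)-4-[(tert-butyldimethylsilyl)oxy]cyclopent-2-en-1-one | O=C1C=C[C@H](O[Si](C)(C)C(C)(C)C)C1 | starting material
21 | (3R,4R)-3-methyl-4-[(tert-butyldimethylsilyl)oxy]cyclopentan-1-one | O=C1C[C@@H](C)[C@H](O[Si](C)(C)C(C)(C)C)C1 | intermediate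
22 | (R)-4-methylcyclopent-2-en-1-one | O=C1C=C[C@H](C)C1 | intermediate
23 | (R)-2-iodo-4-methylcyclopent-2-en-1-one | O=C1C(I)=C[C@H](C)C1 | intermediate
24 | alkenyllithium from 19 (lithium alkoxide form) | C=C(C)[C@H]1C[C@@]2(C)C[C@@H](O[Li])[C@H](C(C)C)[C@@H]2C[C@@H]1C([Li])=C | intermediate
25 | alkenylzinc chloride from 24 | C=C(C)[C@H]1C[C@@]2(C)C[C@@H](O[Li])[C@H](C(C)C)[C@@H]2C[C@@H]1C(=C)[Zn]Cl | intermediate
26 | (4R)-2-{1-[2-hydroxy-3a-methyl-1-(propan-2-yl)-5-(prop-1-en-2-yl)octahydro-1H-inden-6-yl]ethenyl}-4-methylcyclopent-2-en-1-one | C=C(C)[C@H]1C[C@@]2(C)C[C@@H](O)[C@H](C(C)C)[C@@H]2C[C@@H]1C(=C)C1=C[C@H](C)CC1=O | intermediate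
27 | trimethylsilyl enol ether of 28, ring D hydroxyl also silylated | C=C(C)[C@H]1C[C@@]2(C)C[C@@H](O[Si](C)(C)C)[C@H](C(C)C)[C@@H]2C[C@@H]1C(=C)C1=C(O[Si](C)(C)C)C[C@@H](C)[C@@H]1CC=C | intermediate
28 | 3-allyl-4-methyl-2-{1-[hydrindanyl]ethenyl}cyclopentan-1-one, all-trans | C=C(C)[C@H]1C[C@@]2(C)C[C@@H](O)[C@H](C(C)C)[C@@H]2C[C@@H]1C(=C)[C@@H]1[C@@H](CC=C)[C@H](C)CC1=O | intermediate
29 | tetracyclic ketone, A/B fusion trans | C=C1[C@H]2C[C@H]3[C@@H](C(C)C)[C@H](O)C[C@]3(C)C[C@@H]2/C(C)=C\C[C@H]2[C@H](C)CC(=O)[C@H]12 | intermediate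
30 | tertiary hydroperoxide at the A/B fusion carbon | C=C1[C@H]2C[C@H]3[C@@H](C(C)C)[C@H](O)C[C@]3(C)C[C@@H]2/C(C)=C\C[C@H]2[C@H](C)CC(=O)[C@@]12OO | intermediate
31 | tetracyclic ketol, A/B fusion cis | C=C1[C@H]2C[C@H]3[C@@H](C(C)C)[C@H](O)C[C@]3(C)C[C@@H]2/C(C)=C\C[C@H]2[C@H](C)CC(=O)[C@@]12O | intermediate
32 | (S)-1-bromo-2-methylbutane | CC[C@H](C)CBr | starting material
33 | (S)-4-methylhex-1-yne | C#CC[C@@H](C)CC | intermediate
34 | (E)-alkenyl(dimethyl)alane from 33 | C[Al](C)/C=C(\C)C[C@@H](C)CC | intermediate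
35 | (2E,5S)-3,5-dimethylhept-2-en-1-ol | OC/C=C(\C)C[C@@H](C)CC | intermediate
36 | [(2R,3R)-3-methyl-3-[(2S)-2-methylbutyl]oxiran-2-yl]methanol | OC[C@H]1O[C@]1(C)C[C@@H](C)CC | intermediate
37 | (3R,5S)-3,5-dimethylheptane-1,3-diol | OCC[C@](C)(O)C[C@@H](C)CC | intermediate
38 | (3R,5S)-3-hydroxy-3,5-dimethylheptanoic acid | OC(=O)C[C@](C)(O)C[C@@H](C)CC | intermediate
39 | triethylsilyl (3R,5S)-3,5-dimethyl-3-[(triethylsilyl)oxy]heptanoate | CC[Si](CC)(CC)OC(=O)C[C@](C)(O[Si](CC)(CC)CC)C[C@@H](C)CC | intermediate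
40 | (3R,5S)-3,5-dimethyl-3-[(triethylsilyl)oxy]heptanoic acid | OC(=O)C[C@](C)(O[Si](CC)(CC)CC)C[C@@H](C)CC | intermediate
41 | ring D ester of 31 with acid 40 | C=C1[C@H]2C[C@H]3[C@@H](C(C)C)[C@H](OC(=O)C[C@](C)(O[Si](CC)(CC)CC)C[C@@H](C)CC)C[C@]3(C)C[C@@H]2/C(C)=C\C[C@H]2[C@H](C)CC(=O)[C@@]12O | intermediate
42 | acyloin from 41 (new ring A carbinol, both epimers) | C=C1[C@H]2C[C@H]3[C@@H](C(C)C)[C@H](OC(=O)C[C@](C)(O[Si](CC)(CC)CC)C[C@@H](C)CC)C[C@]3(C)C[C@@H]2/C(C)=C\C[C@H]2[C@H](C)C(O)C(=O)[C@@]12O | intermediate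
43 | triethylsilyl ether of the target (side-chain tertiary OH) | C=C1[C@H]2C[C@H]3[C@@H](C(C)C)[C@H](OC(=O)C[C@](C)(O[Si](CC)(CC)CC)C[C@@H](C)CC)C[C@]3(C)C[C@@H]2/C(C)=C\C[C@H]2C(C)=C(O)C(=O)[C@@]12O | intermediate
44 | CNP0110944.3 | C=C1[C@H]2C[C@H]3[C@@H](C(C)C)[C@H](OC(=O)C[C@](C)(O)C[C@@H](C)CC)C[C@]3(C)C[C@@H]2/C(C)=C\C[C@H]2C(C)=C(O)C(=O)[C@@]12O | target

**Count and risks**

Total step count: 30. Longest linear sequence: 21 steps (1, 2, 3, 5–14, 17–20, 27–30).

Most likely to fail:

1. Step 6 (proposed new method). The alkenylnickel may be protonated before it acylates, giving only the reductively cyclised ring C, or oxidative cyclisation may be slow at the fully substituted β-carbon. The fallback uses the known cycloaddition of tethered alkynyl enals and sets out from 9. DIBAL-H at −78 °C should reduce the unhindered conjugated ethyl ester in preference to the neopentyl gem-diester and give the allylic alcohol F1. MnO2 then gives the enal F2. Ni(cod)2/PBu3/Et3B in MeOH/THF should give the bicyclic cyclopentenol F3 as a mixture at the carbinol carbon. Dess–Martin oxidation returns to the route at 11.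

2. Step 19. If the α-carbon of 28 is not cleanly trans, or epimerises, metathesis can close a cyclopentene onto the exocyclic methylene; the base equilibration in step 18 may also move that alkene into conjugation; and the trans-fused precursor may cyclise slowly and oligomerise. The fallback sets out from 27, isolated by non-aqueous work-up. Rubottom oxidation with dimethyldioxirane at −78 °C and acidic work-up should give the hydroxy ketone F4, with oxygen anti to the allyl group. VO(acac)2/t-BuOOH should then epoxidise only the methylene next to the tertiary alcohol to give the epoxy alcohol F5. Metathesis can now close only the eight-membered ring, giving the tetracyclic epoxide F6. Deoxygenation with WCl6/n-BuLi restores the methylene and rejoins the route at 31.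

3. Step 20. Enolisation may occur on the CH2 side of the ketone, oxygen may enter from the wrong face, or over-oxidation may set in. The fallback sets out from 29. Me3SiOTf/Et3N should give the more substituted silyl dienol ether F7 under thermodynamic control. Dimethyldioxirane at −78 °C with acidic work-up (Rubottom oxidation) then oxidises only the electron-rich enol ether and returns to the route at 31.

Further compounds
F1 | step 6 | dimethyl 2-[(3R,5E)-7-hydroxy-5-methylhepta-1,5-dien-3-yl]-2-(4-methylpent-2-yn-1-yl)propanedioate | C=C[C@@H](C/C(C)=C/CO)C(CC#CC(C)C)(C(=O)OC)C(=O)OC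
F2 | step 6 | dimethyl 2-[(3R,5E)-5-methyl-7-oxohepta-1,5-dien-3-yl]-2-(4-methylpent-2-yn-1-yl)propanedioate | C=C[C@@H](C/C(C)=C/C=O)C(CC#CC(C)C)(C(=O)OC)C(=O)OC
F3 | step 6 | dimethyl (3aS,5R)-5-ethenyl-2-hydroxy-3a-methyl-1-(propan-2-yl)-2,3,3a,4,5,7-hexahydro-6H-indene-6,6-dicarboxylate, both C2 epimers | C=C[C@H]1C[C@@]2(C)CC(O)C(C(C)C)=C2CC1(C(=O)OC)C(=O)OC
F4 | step 19 | 2-hydroxy ketone from 27 (tertiary OH trans to the allyl group, exocyclic methylene kept) | C=C(C)[C@H]1C[C@@]2(C)C[C@@H](O)[C@H](C(C)C)[C@@H]2C[C@@H]1C(=C)[C@@]1(O)[C@@H](CC=C)[C@H](C)CC1=O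
F5 | step 19 | epoxide of F4 at the exocyclic methylene | C=C(C)[C@H]1C[C@@]2(C)C[C@@H](O)[C@H](C(C)C)[C@@H]2C[C@@H]1C1(CO1)[C@@]1(O)[C@@H](CC=C)[C@H](C)CC1=O
F6 | step 19 | tetracyclic spiro-epoxide (31 with the methylene as epoxide) | C1OC12[C@H]3C[C@H]4[C@@H](C(C)C)[C@H](O)C[C@]4(C)C[C@@H]3/C(C)=C\C[C@H]3[C@H](C)CC(=O)[C@@]23O
F7 | step 20 | bis(trimethylsilyl) dienol ether of 29 | C=C1[C@H]2C[C@H]3[C@@H](C(C)C)[C@H](O[Si](C)(C)C)C[C@]3(C)C[C@@H]2/C(C)=C\C[C@H]2[C@H](C)CC(O[Si](C)(C)C)=C12
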